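**Retrosynthetic overview**

1. Germacrane locants are used (C1 ketone, C2=C3 enol ether, C4=C5 with C15, C6 lactone carbinol, C7, C8 ester carbinol, C9, C10 with C14, C11 with C13, C12 lactone carbonyl). Target 26 is traced back, through an inverting Mitsunobu esterification at C8 and a conjugate reduction at C11/C13, to the 8α-hydroxy α-methylene lactone 23.
2. 23 is disconnected at C7–C8: an intramolecular chromium-mediated allylation of aldehyde 21, which already holds the 3(2H)-furanone and a 3-(bromomethyl)butenolide. This closes the nine-membered ring O–C3–C4=C5–C6–C7–C8–C9–C10 as the last ring and sets C7 and C8.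
3. Enabling feature: C7 is the β-carbon of the γ-lactone ring (O–C6–C7–C11–C12), it carries the C8 carbinol, and C11 carries C13. This β-(hydroxyalkyl)-α-methyl(ene)-γ-butyrolactone is the retron of γ-attack of a butenolide-derived C13–C11=C7 allyl metal on a C8 aldehyde.
4. 21 comes from ring-closing metathesis of the 2-(bromomethyl)acrylate of a C6 vinyl carbinol (butenolide) and gold-catalysed cyclisation of an α'-hydroxy ynone (furanone). The ynone is made from Weinreb amide 8 (C8–C10, C14, C1; C10 from (S)-lactic acid by Seebach alkylation) and enyne 12 (C2–C7, C15; 4Z olefin from (Z)-3-methylpent-2-en-4-yn-1-ol; C6 by asymmetric vinylation).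
5. Ring order: furanone (step 9), butenolide that becomes the lactone (step 12), nine-membered ring (step 14).

Key step: step 14

Assumption: the macrocyclisation passes through the chair transition state described in step 14, so C8 is formed as the 8α (8S) alcohol and is inverted in the final esterification.

**Route**

Step 1
Reactants: 1 (S)-lactic acid
Product: 2 (2S,5S)-2-tert-butyl-5-methyl-1,3-dioxolan-4-one
Conditions: pivalaldehyde, TsOH·H2O (cat.), H2SO4 (cat.), pentane, reflux, Dean–Stark; cis isomer crystallised at −78 °C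
Reagents that add atoms: pivalaldehyde CC(C)(C)C=O
Why: Acid-catalysed acetalisation (first stage of Seebach self-regeneration of stereocentres) should give mainly the cis-dioxolanone, whose acetal carbon stores the chirality of the lactate carbon.

Step 2
Reactants: 2 (2S,5S)-2-tert-butyl-5-methyl-1,3-dioxolan-4-one; 3 allyl bromide
Product: 5 (2S,5R)-5-allyl-2-tert-butyl-5-methyl-1,3-dioxolan-4-one, via lithium enolate 4 (not isolated)
Conditions: LiN(iPr)2, THF, −78 °C; then 3, −78 → −20 °C
Reagents that add atoms: none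
Why: Seebach enolate alkylation: the allyl group should enter anti to the tert-butyl group, which builds the quaternary carbon (future C10, R) with net retention.

Step 3
Reactants: 5 (2S,5R)-5-allyl-2-tert-butyl-5-methyl-1,3-dioxolan-4-one
Product: 6 (R)-2-hydroxy-N-methoxy-N,2-dimethylpent-4-enamide
Conditions: MeNH(OMe)·HCl, iPrMgCl, THF, −20 → 0 °C
Reagents that add atoms: N,O-dimethylhydroxylamine hydrochloride CNOC.Cl
Why: Weinreb amide formation by aminolysis of the activated dioxolanone carbonyl with the magnesium amide; the hemiacetal collapses with loss of pivalaldehyde and the quaternary centre is not touched.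

Step 4
Reactants: 6 (R)-2-hydroxy-N-methoxy-N,2-dimethylpent-4-enamide
Product: 8 (R)-2-hydroxy-N,4,4-trimethoxy-N,2-dimethylbutanamide, via aldehyde 7 (not isolated)
Conditions: O3, CH2Cl2/MeOH, −78 °C; Me2S; then HC(OMe)3, PPTS, MeOH, rt
Reagents that add atoms: methanol CO; trimethyl orthoformate COC(OC)OC
Why: Ozonolysis of the terminal olefin followed by acetalisation masks the future C8 aldehyde as a dimethyl acetal that tolerates the organometallic and metathesis steps.

Step 5
Reactants: 9 (Z)-3-methylpent-2-en-4-yn-1-ol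
Product: 10 (Z)-3-methylpent-2-en-4-ynal
Conditions: TEMPO (10 mol%), PhI(OAc)2, CH2Cl2, 0 °C → rt; used as a solution
Reagents that add atoms: none
Why: Oxoammonium (TEMPO) oxidation of the allylic alcohol is neutral, so the Z olefin (future C4=C5) should not isomerise.

Step 6
Reactants: 10 (Z)-3-methylpent-2-en-4-ynal
Product: 11 (3S,4Z)-5-methylhepta-1,4-dien-6-yn-3-ol
Conditions: divinylzinc, (S)-diphenyl(1-methylpyrrolidin-2-yl)methanol (10 mol%), toluene/Et2O, −20 °C; aq NH4Cl
Reagents that add atoms: divinylzinc C=C[Zn]C=C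
Why: Amino alcohol-catalysed enantioselective alkenylzinc addition to an enal; the (S)-ligand directs the vinyl group to the Si face and so sets the carbinol carbon (future C6) as S.

Step 7
Reactants: 11 (3S,4Z)-5-methylhepta-1,4-dien-6-yn-3-ol
Product: 12 tert-butyl{[(3S,4Z)-5-methylhepta-1,4-dien-6-yn-3-yl]oxy}dimethylsilane
Conditions: TBSCl, imidazole, DMF, 0 °C → rt
Reagents that add atoms: tert-butyldimethylsilyl chloride CC(C)(C)[Si](C)(C)Cl
Why: Silylation protects the C6 hydroxyl, which would otherwise add to the activated alkyne in step 9 and give a furan.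

Step 8
Reactants: 12 tert-butyl{[(3S,4Z)-5-methylhepta-1,4-dien-6-yn-3-yl]oxy}dimethylsilane; 8 (R)-2-hydroxy-N,4,4-trimethoxy-N,2-dimethylbutanamide
Product: 15 (3S,4Z,9R)-3-(tert-butyldimethylsilyloxy)-9-hydroxy-11,11-dimethoxy-5,9-dimethylundeca-1,4-dien-6-yn-8-one, via lithium acetylide 13 (not isolated), via chloromagnesium alkoxide 14 (not isolated)
Conditions: 12, n-BuLi, THF, −78 °C; 8, iPrMgCl, THF, −40 °C; the two solutions combined, −78 → 0 °C; aq NH4Cl
Reagents that add atoms: none
Why: Weinreb ketone synthesis with an alkynyllithium; the chelated tetrahedral intermediate prevents over-addition and the tertiary hydroxyl is masked as its magnesium alkoxide.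

Step 9
Reactants: 15 (3S,4Z,9R)-3-(tert-butyldimethylsilyloxy)-9-hydroxy-11,11-dimethoxy-5,9-dimethylundeca-1,4-dien-6-yn-8-one
Product: 16 (2R)-5-[(2Z,4S)-4-(tert-butyldimethylsilyloxy)hexa-2,5-dien-2-yl]-2-(2,2-dimethoxyethyl)-2-methylfuran-3(2H)-one
Conditions: (Ph3P)AuCl (5 mol%), AgOTf (5 mol%), toluene, rt
Reagents that add atoms: none
Why: Gold-catalysed 5-endo-dig cycloisomerisation of an α'-hydroxy ynone to a 3(2H)-furanone; the tertiary hydroxyl attacks the β-carbon (C3) of the activated ynone faster than the remote vinyl group can engage the alkyne.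

Step 10
Reactants: 16 (2R)-5-[(2Z,4S)-4-(tert-butyldimethylsilyloxy)hexa-2,5-dien-2-yl]-2-(2,2-dimethoxyethyl)-2-methylfuran-3(2H)-one
Product: 17 (2R)-2-(2,2-dimethoxyethyl)-5-[(2Z,4S)-4-hydroxyhexa-2,5-dien-2-yl]-2-methylfuran-3(2H)-one
Conditions: TBAF, AcOH (1:1), THF, 0 °C → rt
Reagents that add atoms: none
Why: Buffered fluoride desilylation frees the C6 hydroxyl without generating an alkoxide or strong acid, so the acetal and the doubly allylic carbinol should survive.

Step 11
Reactants: 17 (2R)-2-(2,2-dimethoxyethyl)-5-[(2Z,4S)-4-hydroxyhexa-2,5-dien-2-yl]-2-methylfuran-3(2H)-one; 18 2-(bromomethyl)acrylic acid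
Product: 19 (3S,4Z)-5-[(2R)-2-(2,2-dimethoxyethyl)-2-methyl-3-oxo-2,3-dihydrofuran-5-yl]hexa-1,4-dien-3-yl 2-(bromomethyl)prop-2-enoate
Conditions: DCC, DMAP (5 mol%), CH2Cl2, −20 → 0 °C
Reagents that add atoms: none
Why: Steglich esterification with retention at C6; the low DMAP loading and low temperature limit attack of the catalyst on the allylic bromide.

Step 12
Reactants: 19 (3S,4Z)-5-[(2R)-2-(2,2-dimethoxyethyl)-2-methyl-3-oxo-2,3-dihydrofuran-5-yl]hexa-1,4-dien-3-yl 2-(bromomethyl)prop-2-enoate
Product: 20 (5R)-3-(bromomethyl)-5-{(1Z)-2-[(2R)-2-(2,2-dimethoxyethyl)-2-methyl-3-oxo-2,3-dihydrofuran-5-yl]prop-1-en-1-yl}furan-2(5H)-one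
Conditions: second-generation Hoveyda–Grubbs catalyst (10 mol%), toluene, 80 °C, argon sparge
Reagents that add atoms: none
Why: Ring-closing metathesis of the vinyl group with the acrylate olefin closes the five-membered butenolide; the conjugated trisubstituted C4=C5 olefin and the enol ether are inert, and the base-free conditions protect the acidic C6–H.

Step 13
Reactants: 20 (5R)-3-(bromomethyl)-5-{(1Z)-2-[(2R)-2-(2,2-dimethoxyethyl)-2-methyl-3-oxo-2,3-dihydrofuran-5-yl]prop-1-en-1-yl}furan-2(5H)-one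
Product: 21 {(2R)-5-[(1Z)-1-((2R)-4-(bromomethyl)-5-oxo-2,5-dihydrofuran-2-yl)prop-1-en-2-yl]-2-methyl-3-oxo-2,3-dihydrofuran-2-yl}acetaldehyde
Conditions: TFA/H2O (9:1), CH2Cl2, 0 °C; used at once
Reagents that add atoms: water O
Why: Acid hydrolysis of the dimethyl acetal frees the C8 aldehyde without base, which would trigger β-elimination of the furanone oxygen or enolisation at C6.

Step 14
Reactants: 21 {(2R)-5-[(1Z)-1-((2R)-4-(bromomethyl)-5-oxo-2,5-dihydrofuran-2-yl)prop-1-en-2-yl]-2-methyl-3-oxo-2,3-dihydrofuran-2-yl}acetaldehyde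
Product: 23 (6R,7R,8S,10R)-8-hydroxy-3,10-epoxy-1-oxogermacra-2,4Z,11(13)-trien-12,6-olide, via allylchromium dichloride 22 (not isolated)
Conditions: CrCl2 (6 equiv), THF, rt, 21 added by syringe pump over 10 h (final 2 mM); aq NH4Cl
Reagents that add atoms: none
Why: Two equivalents of divalent chromium reduce the C13–Br bond of 21 to allylchromium 22 (trivalent chromium on C13), whose γ-carbon C7 adds to the C8 aldehyde through a six-membered chair (Zimmerman–Traxler) transition state with allyl transposition, so the C7=C11 ring olefin becomes the exocyclic C11=C13 methylene and the chromium alkoxide gives the C8 alcohol on work-up. The closest known reaction types are the chromium-mediated (Nozaki–Hiyama–Kishi type) allylation of aldehydes with 3-(bromomethyl)furan-2(5H)-ones and the intramolecular version with 2-(bromomethyl)acrylates that closes ten-membered germacranolide rings. The nine-membered ring is closed by 9-exo-trig attack of C7 on the aldehyde carbon, and it is the only ring formed. C7 is controlled by C6: the tether reaches C7 on the butenolide face anti to the C6–C5 bond, the face also preferred for attack on 5-substituted butenolides, which gives the trans-fused lactone (7R, H-7α). C8 is controlled by the chair: the allyl unit is locked with C6 trans to C13 (as in an (E)-crotyl metal) and C9 sits equatorial, gauche to C6 as the ring requires, which leads to the anti adduct with the 8α (8S) alcohol. The step needs γ- over α-attack (cyclic transition state), aldehyde over C1 ketone selectivity (allylchromium reagents leave the vinylogous-ester ketone and the lactone untouched) and ring closure over oligomerisation (slow addition at high dilution, helped by the 4Z olefin and the furanone ring, which hold C6 and C10 on the same side of the chain).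

Step 15
Reactants: 23 (6R,7R,8S,10R)-8-hydroxy-3,10-epoxy-1-oxogermacra-2,4Z,11(13)-trien-12,6-olide
Product: 24 (6R,7R,8S,10R,11S)-8-hydroxy-3,10-epoxy-1-oxogermacra-2,4Z-dien-12,6-olide
Conditions: [(Ph3P)CuH]6 (0.5 equiv), toluene, H2O (5 equiv), rt
Reagents that add atoms: none
Why: Stryker conjugate reduction: copper hydride should deliver hydride only to the unhindered exocyclic enoate carbon C13, and protonation of the enolate at C11 anti to the C7–H bond (the face preferred in reductions of trans-fused 6,12-olides) gives the 11S methyl, which is also the more stable all-trans arrangement.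

Step 16
Reactants: 24 (6R,7R,8S,10R,11S)-8-hydroxy-3,10-epoxy-1-oxogermacra-2,4Z-dien-12,6-olide; 25 angelic acid
Product: 26 (6R,7R,8R,10R,11S)-8-angeloyloxy-3,10-epoxy-1-oxogermacra-2,4Z-dien-12,6-olide (target CNP0278264.1)
Conditions: PPh3, DIAD, toluene, 0 °C → rt
Reagents that add atoms: none
Why: Mitsunobu esterification: the carboxylate displaces the oxyphosphonium ion with inversion, which turns the 8α (8S) alcohol into the 8β (8R) angelate under neutral conditions that should keep the Z geometry of the angelate.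

**Compound list**

1 | (S)-lactic acid | C[C@H](O)C(=O)O | starting material
2 | (2S,5S)-2-tert-butyl-5-methyl-1,3-dioxolan-4-one | C[C@@H]1O[C@H](C(C)(C)C)OC1=O | intermediate
3 | allyl bromide | C=CCBr | starting material
4 | lithium (2S)-2-tert-butyl-5-methyl-1,3-dioxol-4-olate (enolate, not isolated) | CC1=C(O[Li])O[C@@H](C(C)(C)C)O1 | intermediate
5 | (2S,5R)-5-allyl-2-tert-butyl-5-methyl-1,3-dioxolan-4-one | C=CC[C@@]1(C)O[C@H](C(C)(C)C)OC1=O | intermediate
6 | (R)-2-hydroxy-N-methoxy-N,2-dimethylpent-4-enamide | C=CC[C@@](C)(O)C(=O)N(C)OC | intermediate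
7 | (R)-2-hydroxy-N-methoxy-N,2-dimethyl-4-oxobutanamide (not isolated) | O=CC[C@@](C)(O)C(=O)N(C)OC | intermediate
8 | (R)-2-hydroxy-N,4,4-trimethoxy-N,2-dimethylbutanamide | COC(OC)C[C@@](C)(O)C(=O)N(C)OC | intermediate
9 | (Z)-3-methylpent-2-en-4-yn-1-ol | C#C/C(C)=C\CO | starting material
10 | (Z)-3-methylpent-2-en-4-ynal | C#C/C(C)=C\C=O | intermediate
11 | (3S,4Z)-5-methylhepta-1,4-dien-6-yn-3-ol | C#C/C(C)=C\[C@@H](O)C=C | intermediate
12 | tert-butyl{[(3S,4Z)-5-methylhepta-1,4-dien-6-yn-3-yl]oxy}dimethylsilane | C#C/C(C)=C\[C@@H](O[Si](C)(C)C(C)(C)C)C=C | intermediate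
13 | lithium acetylide of 12 (not isolated) | [Li]C#C/C(C)=C\[C@@H](O[Si](C)(C)C(C)(C)C)C=C | intermediate
14 | chloromagnesium alkoxide of 8 (not isolated) | COC(OC)C[C@@](C)(O[Mg]Cl)C(=O)N(C)OC | intermediate
15 | (3S,4Z,9R)-3-(tert-butyldimethylsilyloxy)-9-hydroxy-11,11-dimethoxy-5,9-dimethylundeca-1,4-dien-6-yn-8-one | COC(OC)C[C@@](C)(O)C(=O)C#C/C(C)=C\[C@@H](O[Si](C)(C)C(C)(C)C)C=C | intermediate
16 | (2R)-5-[(2Z,4S)-4-(tert-butyldimethylsilyloxy)hexa-2,5-dien-2-yl]-2-(2,2-dimethoxyethyl)-2-methylfuran-3(2H)-one | COC(OC)C[C@@]1(C)OC(=CC1=O)/C(C)=C\[C@@H](O[Si](C)(C)C(C)(C)C)C=C | intermediate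
17 | (2R)-2-(2,2-dimethoxyethyl)-5-[(2Z,4S)-4-hydroxyhexa-2,5-dien-2-yl]-2-methylfuran-3(2H)-one | COC(OC)C[C@@]1(C)OC(=CC1=O)/C(C)=C\[C@@H](O)C=C | intermediate
18 | 2-(bromomethyl)acrylic acid | C=C(CBr)C(=O)O | starting material
19 | (3S,4Z)-5-[(2R)-2-(2,2-dimethoxyethyl)-2-methyl-3-oxo-2,3-dihydrofuran-5-yl]hexa-1,4-dien-3-yl 2-(bromomethyl)prop-2-enoate | COC(OC)C[C@@]1(C)OC(=CC1=O)/C(C)=C\[C@@H](OC(=O)C(=C)CBr)C=C | intermediate
20 | (5R)-3-(bromomethyl)-5-{(1Z)-2-[(2R)-2-(2,2-dimethoxyethyl)-2-methyl-3-oxo-2,3-dihydrofuran-5-yl]prop-1-en-1-yl}furan-2(5H)-one | COC(OC)C[C@@]1(C)OC(=CC1=O)/C(C)=C\[C@H]1OC(=O)C(CBr)=C1 | intermediate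
21 | {(2R)-5-[(1Z)-1-((2R)-4-(bromomethyl)-5-oxo-2,5-dihydrofuran-2-yl)prop-1-en-2-yl]-2-methyl-3-oxo-2,3-dihydrofuran-2-yl}acetaldehyde | O=CC[C@@]1(C)OC(=CC1=O)/C(C)=C\[C@H]1OC(=O)C(CBr)=C1 | intermediate
22 | allylchromium dichloride derived from 21 (trivalent chromium on C13, not isolated) | O=CC[C@@]1(C)OC(=CC1=O)/C(C)=C\[C@H]1OC(=O)C(C[Cr](Cl)Cl)=C1 | intermediate
23 | (6R,7R,8S,10R)-8-hydroxy-3,10-epoxy-1-oxogermacra-2,4Z,11(13)-trien-12,6-olide (8α-hydroxy, trans-fused α-methylene lactone) | O[C@H]1C[C@@]2(C)OC(=CC2=O)/C(C)=C\[C@H]2OC(=O)C(=C)[C@@H]21 | intermediate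
24 | (6R,7R,8S,10R,11S)-8-hydroxy-3,10-epoxy-1-oxogermacra-2,4Z-dien-12,6-olide (8α-hydroxy, 11βH) | O[C@H]1C[C@@]2(C)OC(=CC2=O)/C(C)=C\[C@H]2OC(=O)[C@@H](C)[C@@H]21 | intermediate
25 | angelic acid, (Z)-2-methylbut-2-enoic acid | C/C=C(/C)C(=O)O | starting material
26 | (6R,7R,8R,10R,11S)-8-angeloyloxy-3,10-epoxy-1-oxogermacra-2,4Z-dien-12,6-olide (CNP0278264.1) | C/C=C(/C)C(=O)O[C@@H]1C[C@@]2(C)OC(=CC2=O)/C(C)=C\[C@H]2OC(=O)[C@@H](C)[C@@H]21 | target

**Step count**

Total steps: 16. Longest linear sequence: 13 steps (steps 1–4 and 8–16, from (S)-lactic acid).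

**Steps most likely to fail**

Step 14. The risk is that intermolecular allylation (oligomers) outruns closure of the strained trans-fused nine-membered ring, or that facial control at C8 is lost if a boat transition state competes. The fallback sets out from 21 and comes back at 23. The allylic bromide of 21 is converted with hexamethylditin and Pd(PPh3)4 (cat.) in THF into the allylstannane aldehyde {(2R)-2-methyl-3-oxo-5-[(1Z)-1-{(2R)-5-oxo-4-[(trimethylstannyl)methyl]-2,5-dihydrofuran-2-yl}prop-1-en-2-yl]-2,3-dihydrofuran-2-yl}acetaldehyde F1. F1 is then cyclised with BF3·OEt2 in CH2Cl2 at −78 °C under high dilution. This Lewis acid-promoted SE2' addition of an allylstannane to an aldehyde runs through an open transition state without a bridging metal, is a known way to close medium and large rings, and should give 23.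

Step 16. The risk is elimination toward C8=C9 from the oxyphosphonium ion, participation of the lactone carbonyl (retention or translactonisation), or phosphine-induced isomerisation of the angelate to the tiglate. The fallback sets out from 24 and comes back at 26. Oxidation of 24 with Dess–Martin periodinane gives the 8-oxo derivative of 24 (3,10-epoxy-1,8-dioxogermacra-2,4Z-dien-12,6-olide, other centres unchanged) F2. Reduction with NaBH4 in MeOH/THF at −78 °C, with hydride entering from the α-face away from the β-oriented C14 methyl and lactone, should give the 8β-alcohol (6R,7R,8R,10R,11S)-8-hydroxy-3,10-epoxy-1-oxogermacra-2,4Z-dien-12,6-olide F3. Esterification with retention by the mixed anhydride of angelic acid 25 and 2,4,6-trichlorobenzoyl chloride (Et3N, toluene, 80 °C; Yamaguchi conditions) then gives 26.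

Step 12. The risk is decomposition of the ruthenium carbene by the allylic bromide and slow ring closure onto the electron-poor 1,1-disubstituted acrylate. The fallback sets out from 17 and comes back at 20, and introduces the bromide only after the metathesis. Alcohol 17 is esterified (DCC, DMAP) with 2-{[(tert-butyldimethylsilyl)oxy]methyl}prop-2-enoic acid to (3S,4Z)-5-[(2R)-2-(2,2-dimethoxyethyl)-2-methyl-3-oxo-2,3-dihydrofuran-5-yl]hexa-1,4-dien-3-yl 2-{[(tert-butyldimethylsilyl)oxy]methyl}prop-2-enoate F4. Ring-closing metathesis gives (5R)-3-{[(tert-butyldimethylsilyl)oxy]methyl}-5-{(1Z)-2-[(2R)-2-(2,2-dimethoxyethyl)-2-methyl-3-oxo-2,3-dihydrofuran-5-yl]prop-1-en-1-yl}furan-2(5H)-one F5. TBAF/AcOH gives (5R)-5-{(1Z)-2-[(2R)-2-(2,2-dimethoxyethyl)-2-methyl-3-oxo-2,3-dihydrofuran-5-yl]prop-1-en-1-yl}-3-(hydroxymethyl)furan-2(5H)-one F6, and PBr3 in Et2O at −20 °C gives 20.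

**Further compounds**

F1 | step 14 | {(2R)-2-methyl-3-oxo-5-[(1Z)-1-{(2R)-5-oxo-4-[(trimethylstannyl)methyl]-2,5-dihydrofuran-2-yl}prop-1-en-2-yl]-2,3-dihydrofuran-2-yl}acetaldehyde | O=CC[C@@]1(C)OC(=CC1=O)/C(C)=C\[C@H]1OC(=O)C(C[Sn](C)(C)C)=C1
F2 | step 16 | 8-oxo derivative of 24 (3,10-epoxy-1,8-dioxogermacra-2,4Z-dien-12,6-olide) | O=C1C[C@@]2(C)OC(=CC2=O)/C(C)=C\[C@H]2OC(=O)[C@@H](C)[C@@H]21
F3 | step 16 | (6R,7R,8R,10R,11S)-8-hydroxy-3,10-epoxy-1-oxogermacra-2,4Z-dien-12,6-olide | O[C@@H]1C[C@@]2(C)OC(=CC2=O)/C(C)=C\[C@H]2OC(=O)[C@@H](C)[C@@H]21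
F4 | step 12 | (3S,4Z)-5-[(2R)-2-(2,2-dimethoxyethyl)-2-methyl-3-oxo-2,3-dihydrofuran-5-yl]hexa-1,4-dien-3-yl 2-{[(tert-butyldimethylsilyl)oxy]methyl}prop-2-enoate | COC(OC)C[C@@]1(C)OC(=CC1=O)/C(C)=C\[C@@H](OC(=O)C(=C)CO[Si](C)(C)C(C)(C)C)C=C
F5 | step 12 | (5R)-3-{[(tert-butyldimethylsilyl)oxy]methyl}-5-{(1Z)-2-[(2R)-2-(2,2-dimethoxyethyl)-2-methyl-3-oxo-2,3-dihydrofuran-5-yl]prop-1-en-1-yl}furan-2(5H)-one | COC(OC)C[C@@]1(C)OC(=CC1=O)/C(C)=C\[C@H]1OC(=O)C(CO[Si](C)(C)C(C)(C)C)=C1
F6 | step 12 | (5R)-5-{(1Z)-2-[(2R)-2-(2,2-dimethoxyethyl)-2-methyl-3-oxo-2,3-dihydrofuran-5-yl]prop-1-en-1-yl}-3-(hydroxymethyl)furan-2(5H)-one | COC(OC)C[C@@]1(C)OC(=CC1=O)/C(C)=C\[C@H]1OC(=O)C(CO)=C1
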